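**Strategy.** Ring B (seven-membered) is cut at C5–C6 and C1–C10 (C1 methyl-bearing fusion carbon, C2 angelate carbon, C4 carbinol, C5 fusion CH, C6 aryl-ester carbon, C8=C9 alkene). These bonds leave the β carbon C5 and the α carbon C1 of a C2 ketone in five-membered ring A, so one flask suffices. A C6 dithiane anion adds to C5 of a 4-silyloxy-2-methylcyclopentenone, and the C1 enolate is then allylated at C10, closing ring B cis-fused and setting C5 and C1. The precursor is a 2-substituted 1,3-dithiane with a Z-2-methylbut-2-enyl chain ending in a C10 alkoxide, which is made a leaving group only after the conjugate addition.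

Key step: step 7

Remark: 1 and 4 are taken as catalogue compounds. No halide is carried at C10 of the dithiane, because a C6 carbanion facing a cis-allylic halide would close to a cyclopentene (and the alkyllithium base would attack the halide) before the enone is met. Bicyclic compounds are named with the numbering above (ring A = C1–C5; ring B = C1, C5–C10; "spiro-dithiane at C6" means C6 is C2 of a 1,3-dithiane).

Step 1
Reactants: 1 (4S)-4-(tert-butyldimethylsilyloxy)cyclopent-2-en-1-one
Product: 2 (4S)-4-(tert-butyldimethylsilyloxy)-2-iodocyclopent-2-en-1-one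
Conditions: I2, pyridine, CH2Cl2, 0 °C → rt
Reagents that add atoms: iodine, II
Why: α-Iodination of the enone by pyridine addition, iodination and elimination (Baylis–Hillman-type), which leaves the C4 stereocentre and the silyl ether untouched.

Step 2
Reactants: 2 (4S)-4-(tert-butyldimethylsilyloxy)-2-iodocyclopent-2-en-1-one
Product: 3 (4S)-4-(tert-butyldimethylsilyloxy)-2-methylcyclopent-2-en-1-one
Conditions: Me4Sn, PdCl2(PhCN)2 (5 mol %), AsPh3, CuI (10 mol %), NMP, 80 °C
Reagents that add atoms: tetramethylstannane, C[Sn](C)(C)C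
Why: Stille coupling of the α-iodoenone under neutral conditions, so the base-sensitive β-silyloxy enone should neither eliminate nor racemise.

Step 3
Reactants: 4 4,4-diethoxybut-1-yne; 5 propane-1,3-dithiol
Product: 6 2-(prop-2-yn-1-yl)-1,3-dithiane
Conditions: BF3·OEt2 (20 mol %), CH2Cl2, 0 °C → rt
Reagents that add atoms: none
Why: Lewis acid-catalysed transthioacetalisation of the acetal gives the dithiane directly, so the isomerisation-prone free but-3-ynal is never handled.

Step 4
Reactants: 6 2-(prop-2-yn-1-yl)-1,3-dithiane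
Product: 8 methyl 4-(1,3-dithian-2-yl)but-2-ynoate, via lithium alkynide 7 (not isolated)
Conditions: nBuLi (1.05 equiv), THF, −78 °C; ClCO2Me, −78 → 0 °C
Reagents that add atoms: methyl chloroformate, COC(=O)Cl
Why: The alkyne C–H is far more acidic than the dithiane C–H, so one equivalent of base gives only the alkynide, which is acylated by the chloroformate (alkynoate synthesis).

Step 5
Reactants: 8 methyl 4-(1,3-dithian-2-yl)but-2-ynoate
Product: 9 methyl (2Z)-4-(1,3-dithian-2-yl)-3-methylbut-2-enoate
Conditions: Me2CuLi (from CuI and 2 MeLi), THF, −78 °C; MeOH, −78 °C, then aq. NH4Cl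
Reagents that add atoms: lithium dimethylcuprate, [Li+].C[Cu-]C
Why: syn-Carbocupration of the alkynoate and cold protonation put methyl and hydrogen on the same side, so the dithianylmethyl group stays cis to the ester and the Z geometry of the future C8=C9 alkene is fixed.

Step 6
Reactants: 9 methyl (2Z)-4-(1,3-dithian-2-yl)-3-methylbut-2-enoate
Product: 10 (2Z)-4-(1,3-dithian-2-yl)-3-methylbut-2-en-1-ol
Conditions: iBu2AlH (2.5 equiv), CH2Cl2, −78 → −20 °C; aq. potassium sodium tartrate
Reagents that add atoms: none
Why: 1,2-Reduction of the conjugated ester by the aluminium hydride gives the allylic alcohol without touching the alkene geometry or the dithiane.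

Step 7
Reactants: 10 (2Z)-4-(1,3-dithian-2-yl)-3-methylbut-2-en-1-ol; 3 (4S)-4-(tert-butyldimethylsilyloxy)-2-methylcyclopent-2-en-1-one
Product: 14 (1R,4S,5S) cis-fused ketone: C2 ketone; C4 tert-butyldimethylsilyloxy; spiro-dithiane at C6; C8=C9 alkene; methyl groups on C1 and C8, via dilithio dithiane alkoxide 11 (not isolated), via Michael adduct dilithium enolate alkoxide 12 (not isolated), via lithium enolate allylic acetate 13 (not isolated)
Conditions: nBuLi (2.1 equiv), THF, −30 °C; HMPA, −78 °C, then 3; Ac2O (1.05 equiv), −78 °C; Et3B (1.1 equiv), Pd(PPh3)4 (5 mol %), −78 °C → rt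
Reagents that add atoms: none
Why: Proposed new method: the C6 carbanion of 11 adds 1,4 to 3 (HMPA-separated ion pair, as in known lithiodithiane conjugate additions), Ac2O then acetylates the C10 alkoxide (an O-acetylated enolate would pass its acetyl on to the more basic alkoxide), and zerovalent palladium ionises the allylic acetate so that the C1 enolate, held as its triethylborate, is allylated at C10; the closest known reactions are conjugate addition followed by palladium-catalysed enolate allylation and the Tsuji–Trost allylation of preformed ketone enoxyborates with allylic acetates, which keeps the enolate position, whereas their union on a tethered pair is untested. Ring B closes by attack of C1 on the unsubstituted allyl terminus C10 (formally 7-exo-tet at C10 with the allyl unit inside the new ring), the alternative five-membered closure at C8 being blocked because it would join two quaternary carbons. C5 is set by approach of the tertiary carbanion anti to the C4 silyloxy group. C1 is set by the tether: the Z alkene keeps C7 and C10 on one side, so C10 can reach the enolate only on the face that already carries C6, which gives the cis fusion with the methyl group on the other face. The step needs 1,4 over 1,2 addition (HMPA), C over O allylation (soft allylpalladium electrophile) and an enolate that stays at C1, because a C3 enolate would expel the C4 silyloxy group; the conjugate addition itself fixes that position and the borate prevents proton exchange. The C10 oxygen stays an alkoxide until C5–C6 exists, since a C6 carbanion facing a C10 leaving group across the cis alkene would close to a cyclopentene.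

Step 8
Reactants: 14 (1R,4S,5S) cis-fused C2 ketone
Product: 15 (1R,2S,4S,5S) C2 alcohol of 14, hydroxyl on the face opposite the C1 methyl group
Conditions: (R)-2-methyl-CBS-oxazaborolidine (30 mol %), catecholborane, toluene, −78 → −40 °C
Reagents that add atoms: none
Why: Corey–Bakshi–Shibata reduction in which quaternary C1 is the large and C3 the small ketone substituent, so the (R)-catalyst should deliver hydride to the face cis to the C1 methyl group and set (2S); catecholborane is used because it should leave the C8=C9 alkene alone.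

Step 9
Reactants: 15 (1R,2S,4S,5S) C2 alcohol
Product: 16 C2 4-methoxybenzyl ether of 15
Conditions: NaH, 4-methoxybenzyl chloride, Bu4NI (cat.), DMF, 0 °C → rt
Reagents that add atoms: 4-methoxybenzyl chloride, COc1ccc(CCl)cc1
Why: Williamson etherification; an ether rather than an ester is placed at C2 so that the later C4 ketone cannot lose the C2 oxygen by β-elimination, and it should survive fluoride, organocerium, MeI and borohydride.

Step 10
Reactants: 16 C2 4-methoxybenzyl ether with C4 silyl ether
Product: 17 C4 alcohol (silyl group removed from 16)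
Conditions: HF·pyridine, pyridine, THF, 0 °C → rt
Reagents that add atoms: none
Why: Fluoride cleavage of the secondary silyl ether, to which the benzyl-type ether, the dithiane and the alkene are inert.

Step 11
Reactants: 17 C4 alcohol
Product: 18 (1R,2S,5S) C4 ketone
Conditions: SO3·pyridine, DMSO, iPr2NEt, CH2Cl2, 0 °C
Reagents that add atoms: none
Why: Parikh–Doering oxidation; activated DMSO does not attack dithiane sulfur, and the mild base at 0 °C should leave the C5 stereocentre next to the new ketone intact.

Step 12
Reactants: 18 (1R,2S,5S) C4 ketone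
Product: 19 (1R,2S,4S,5S) C4 tertiary alcohol, isopropyl cis to C5–H
Conditions: iPrMgCl, CeCl3, THF, −78 → −40 °C; aq. NH4Cl
Reagents that add atoms: isopropylmagnesium chloride, CC(C)[Mg]Cl
Why: Organocerium 1,2-addition, whose low basicity suppresses enolisation and β-hydride reduction; attack on the convex face of the cis-fused bicycle (cis to C5–H, away from the C6 dithiane) should set (4S).

Step 13
Reactants: 19 (1R,2S,4S,5S) C4 tertiary alcohol with C6 dithiane
Product: 20 (1R,2S,4S,5S) C6 ketone (β-hydroxy ketone)
Conditions: MeI (excess), CaCO3, MeCN/H2O 9:1, 45 °C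
Reagents that add atoms: water, O
Why: S-Methylation and hydrolysis of the dithiane under neutral buffering, so the β,γ-unsaturated β'-hydroxy ketone should neither conjugate, epimerise at C5 nor undergo retro-aldol cleavage before it is reduced.

Step 14
Reactants: 20 (1R,2S,4S,5S) C6 ketone
Product: 21 (1R,2S,4S,5R,6R) C4,C6 diol
Conditions: Me4NBH(OAc)3, MeCN/AcOH 1:1, −30 °C
Reagents that add atoms: none
Why: Evans–Saksena reduction: the acetoxyborohydride bound to the C4 oxygen delivers hydride internally to the C6 carbonyl and should give the anti-1,3-diol, that is (6R).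

Step 15
Reactants: 21 (1R,2S,4S,5R,6R) diol; 22 3,4,5-trimethoxybenzoyl chloride
Product: 23 C6 3,4,5-trimethoxybenzoate of 21
Conditions: Et3N, DMAP (cat.), CH2Cl2, 0 °C → rt
Reagents that add atoms: none
Why: Nucleophile-catalysed acylation of the only free secondary hydroxyl; the tertiary C4 hydroxyl does not react.

Step 16
Reactants: 23 C6 ester with C2 4-methoxybenzyl ether
Product: 24 C2 alcohol: (1R,2S,4S,5R,6R) 2,4-diol 6-(3,4,5-trimethoxybenzoate)
Conditions: DDQ, CH2Cl2/pH 7 buffer 10:1, 0 °C
Reagents that add atoms: none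
Why: Oxidative cleavage of the 4-methoxybenzyl ether by hydride abstraction; the acyl-substituted trimethoxyarene, the alkene and the esters are not oxidised.

Step 17
Reactants: 24 C2 alcohol; 25 angelic acid, (2Z)-2-methylbut-2-enoic acid
Product: 27 target CNP0112256.1: (1R,2S,4S,5R,6R) C2 (2Z)-2-methylbut-2-enoate; C4 hydroxy and isopropyl; C6 3,4,5-trimethoxybenzoate; C8=C9 alkene; methyl groups on C1 and C8, via angelic 2,4,6-trichlorobenzoic anhydride 26 (not isolated)
Conditions: 2,4,6-trichlorobenzoyl chloride, Et3N, toluene, rt; then 24, 75 °C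
Reagents that add atoms: none
Why: Yamaguchi esterification run without a nucleophilic catalyst, which should keep the Z geometry of the acyl group (such catalysts isomerise it by conjugate addition); only the secondary C2 hydroxyl is acylated.

**Compound list**

1 | (4S)-4-(tert-butyldimethylsilyloxy)cyclopent-2-en-1-one | O=C1C=C[C@@H](O[Si](C)(C)C(C)(C)C)C1 | starting material
2 | (4S)-4-(tert-butyldimethylsilyloxy)-2-iodocyclopent-2-en-1-one | O=C1C(I)=C[C@@H](O[Si](C)(C)C(C)(C)C)C1 | intermediate
3 | (4S)-4-(tert-butyldimethylsilyloxy)-2-methylcyclopent-2-en-1-one | CC1=C[C@@H](O[Si](C)(C)C(C)(C)C)CC1=O | intermediate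
4 | 4,4-diethoxybut-1-yne | C#CCC(OCC)OCC | starting material
5 | propane-1,3-dithiol | SCCCS | starting material
6 | 2-(prop-2-yn-1-yl)-1,3-dithiane | C#CCC1SCCCS1 | intermediate
7 | lithium alkynide of 6 | [Li+].[C-]#CCC1SCCCS1 | intermediate (not isolated)
8 | methyl 4-(1,3-dithian-2-yl)but-2-ynoate | COC(=O)C#CCC1SCCCS1 | intermediate
9 | methyl (2Z)-4-(1,3-dithian-2-yl)-3-methylbut-2-enoate | COC(=O)/C=C(C)\CC1SCCCS1 | intermediate
10 | (2Z)-4-(1,3-dithian-2-yl)-3-methylbut-2-en-1-ol | OC/C=C(C)\CC1SCCCS1 | intermediate
11 | dilithio derivative of 10 (C10 alkoxide, C6 carbanion) | [Li+].[Li+].[O-]C/C=C(C)\C[C-]1SCCCS1 | intermediate (not isolated)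
12 | Michael adduct, dilithium C1=C2 enolate and C10 alkoxide, (4S,5S) | [Li+].[Li+].CC1=C([O-])C[C@H](O[Si](C)(C)C(C)(C)C)[C@H]1C2(SCCCS2)C/C(C)=C\C[O-] | intermediate (not isolated)
13 | lithium C1=C2 enolate with C10 allylic acetate, (4S,5S) | [Li+].CC1=C([O-])C[C@H](O[Si](C)(C)C(C)(C)C)[C@H]1C2(SCCCS2)C/C(C)=C\COC(C)=O | intermediate (not isolated)
14 | (1R,4S,5S) cis-fused bicyclic C2 ketone; C4 OTBS; spiro-dithiane at C6; C8=C9; CH3 on C1 and C8 (C5–H, C1–CH3 and C4–O on one face) | O=C1C[C@H](O[Si](C)(C)C(C)(C)C)[C@H]2C3(SCCCS3)CC(C)=CC[C@@]12C | intermediate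
15 | (1R,2S,4S,5S) C2 alcohol of 14 (C2–OH opposite to C1–CH3) | O[C@H]1C[C@H](O[Si](C)(C)C(C)(C)C)[C@H]2C3(SCCCS3)CC(C)=CC[C@@]12C | intermediate
16 | C2 4-methoxybenzyl ether of 15 | COc1ccc(CO[C@H]2C[C@H](O[Si](C)(C)C(C)(C)C)[C@H]3C4(SCCCS4)CC(C)=CC[C@@]23C)cc1 | intermediate
17 | C4 alcohol (16 without the silyl group) | COc1ccc(CO[C@H]2C[C@H](O)[C@H]3C4(SCCCS4)CC(C)=CC[C@@]23C)cc1 | intermediate
18 | (1R,2S,5S) C4 ketone | COc1ccc(CO[C@H]2CC(=O)[C@H]3C4(SCCCS4)CC(C)=CC[C@@]23C)cc1 | intermediate
19 | (1R,2S,4S,5S) C4 tertiary alcohol, isopropyl cis to C5–H | COc1ccc(CO[C@H]2C[C@](O)(C(C)C)[C@H]3C4(SCCCS4)CC(C)=CC[C@@]23C)cc1 | intermediate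
20 | (1R,2S,4S,5S) C6 ketone | COc1ccc(CO[C@H]2C[C@](O)(C(C)C)[C@H]3C(=O)CC(C)=CC[C@@]23C)cc1 | intermediate
21 | (1R,2S,4S,5R,6R) C4,C6 diol (C6–OH cis to C5–H) | COc1ccc(CO[C@H]2C[C@](O)(C(C)C)[C@H]3[C@H](O)CC(C)=CC[C@@]23C)cc1 | intermediate
22 | 3,4,5-trimethoxybenzoyl chloride | COc1cc(C(=O)Cl)cc(OC)c1OC | starting material
23 | C6 3,4,5-trimethoxybenzoate of 21 | COc1ccc(CO[C@H]2C[C@](O)(C(C)C)[C@H]3[C@H](OC(=O)c4cc(OC)c(OC)c(OC)c4)CC(C)=CC[C@@]23C)cc1 | intermediate
24 | (1R,2S,4S,5R,6R) 2,4-diol 6-(3,4,5-trimethoxybenzoate) | O[C@H]1C[C@](O)(C(C)C)[C@H]2[C@H](OC(=O)c3cc(OC)c(OC)c(OC)c3)CC(C)=CC[C@@]12C | intermediate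
25 | angelic acid, (2Z)-2-methylbut-2-enoic acid | C/C=C(/C)C(=O)O | starting material
26 | angelic 2,4,6-trichlorobenzoic anhydride | C/C=C(/C)C(=O)OC(=O)c1c(Cl)cc(Cl)cc1Cl | intermediate (not isolated)
27 | CNP0112256.1, (1R,2S,4S,5R,6R) | C/C=C(/C)C(=O)O[C@H]1C[C@](O)(C(C)C)[C@H]2[C@H](OC(=O)c3cc(OC)c(OC)c(OC)c3)CC(C)=CC[C@@]12C | target

**Step count.** Total: 17 steps. Longest linear sequence: 15 steps (steps 3–17, from 4 and 5); steps 1–2 form the second branch.

**Steps most likely to fail**

1. Step 7 (proposed new method). The alkoxide may not be acylated cleanly in the presence of the enolate. The allylpalladium intermediate may close at C8 or lose a proton to a diene. Proton exchange may move the enolate to C3 and expel the C4 silyloxy group. Fallback, by stepwise alkylation of a regiodefined enolate (known chemistry), from 10 and 3 back to 14: 10 is silylated (Et3SiCl, imidazole) to triethyl{[(2Z)-4-(1,3-dithian-2-yl)-3-methylbut-2-en-1-yl]oxy}silane F1. Lithiation (nBuLi, THF, −30 °C), addition to 3 in THF/HMPA at −78 °C and quenching with Ac2O should give the C1=C2 enol acetate of the Michael adduct with C10 triethylsilyl ether F2. HF·pyridine buffered with pyridine removes the primary silyl group to give the enol acetate allylic alcohol F3. MsCl, LiCl and 2,4,6-collidine in DMF give the enol acetate allylic chloride F4. MeLi (2 equiv, THF, −78 → 0 °C) cleaves the enol acetate to the C1 lithium enolate regiospecifically, which displaces chloride at C10 and returns the route to 14.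

2. Step 12. The congested C4 ketone may enolise towards C3 or C5, or accept hydride from the isopropyl reagent instead of adding it, or be attacked on the concave face. Fallback from 18 back to 19: the smaller, hydride-free isopropenyl nucleophile (isopropenylmagnesium bromide, CeCl3, THF, −78 °C) should give the C4 isopropenyl carbinol F5. Diimide reduction of its 1,1-disubstituted alkene (2-nitrobenzenesulfonylhydrazide, Et3N, CH2Cl2) tolerates sulfur, should spare the trisubstituted ring alkene, and gives 19.

3. Step 17. Acylation of the hindered C2 hydroxyl next to quaternary C1 may be slow, and the activated acyl group may isomerise from Z to E (tiglate) during the prolonged heating. Fallback from 24 to 27: esterification with 2-[bis(2,2,2-trifluoroethoxy)phosphoryl]propanoic acid (DCC, DMAP, CH2Cl2) gives the C2 2-[bis(2,2,2-trifluoroethoxy)phosphoryl]propanoate F6. Still–Gennari olefination with acetaldehyde (KN(SiMe3)2, 18-crown-6, THF, −78 °C) then builds the Z-2-methylbut-2-enoate on the molecule and gives 27.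

**Further compounds**

F1 | step 7 | triethyl{[(2Z)-4-(1,3-dithian-2-yl)-3-methylbut-2-en-1-yl]oxy}silane | CC[Si](CC)(CC)OC/C=C(C)\CC1SCCCS1
F2 | step 7 | C1=C2 enol acetate of the Michael adduct with C10 triethylsilyl ether, (4S,5S) | CC1=C(OC(C)=O)C[C@H](O[Si](C)(C)C(C)(C)C)[C@H]1C2(SCCCS2)C/C(C)=C\CO[Si](CC)(CC)CC
F3 | step 7 | enol acetate allylic alcohol, (4S,5S) | CC1=C(OC(C)=O)C[C@H](O[Si](C)(C)C(C)(C)C)[C@H]1C2(SCCCS2)C/C(C)=C\CO
F4 | step 7 | enol acetate allylic chloride, (4S,5S) | CC1=C(OC(C)=O)C[C@H](O[Si](C)(C)C(C)(C)C)[C@H]1C2(SCCCS2)C/C(C)=C\CCl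
F5 | step 12 | C4 isopropenyl carbinol (isopropenyl cis to C5–H) | COc1ccc(CO[C@H]2C[C@](O)(C(C)=C)[C@H]3C4(SCCCS4)CC(C)=CC[C@@]23C)cc1
F6 | step 17 | C2 2-[bis(2,2,2-trifluoroethoxy)phosphoryl]propanoate of 24 | CC(C(=O)O[C@H]1C[C@](O)(C(C)C)[C@H]2[C@H](OC(=O)c3cc(OC)c(OC)c(OC)c3)CC(C)=CC[C@@]12C)P(=O)(OCC(F)(F)F)OCC(F)(F)F
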